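The target is a linear pentamer: butyrylfilicinic acid rings A and E flank three butyrylphloroglucinol rings B, C and D, all joined by CH2 bridges. The route rests on cutting the two aryl–CH2 bonds at C3 and C5 of central ring C, carbons that each sit between two oxygen-bearing ring carbons. One double Negishi coupling of a tri-O-benzyl 3,5-diiodobutyrophenone (ring C) with two equivalents of a ketone-bearing benzylic zinc chloride (rings B and D) makes both bonds and fixes the B–C–D order without bridge scrambling. Benzyl ethers permit neutral hydrogenolysis; rings A and E are then attached through a preformed Mannich base. All five rings derive from butyrylphloroglucinol.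

Key step: step 8

Remark: the target has no stereocentre; its end rings are drawn as one of several equivalent enol tautomers, and the benzylic zinc reagent is written as the monomeric chloride although it is a LiCl adduct in THF.

Step 1
Reactants: 1 phloroglucinol (anhydrous); 2 butyryl chloride
Product: 3 butyrylphloroglucinol (1-(2,4,6-trihydroxyphenyl)butan-1-one)
Conditions: AlCl3 (4 equiv), PhNO2/CH2Cl2, 0 °C to 45 °C; then ice/1 M HCl
Reagents that add atoms: none
Why: Friedel–Crafts C-acylation of the very electron-rich triol should stop at the monoketone because the chelated acyl group deactivates the ring towards a second acylation.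

Step 2
Reactants: 3 butyrylphloroglucinol
Product: 4 1-[2,4,6-tris(benzyloxy)phenyl]butan-1-one
Conditions: BnBr (3.6 equiv), K2CO3 (5 equiv), DMF, 70 °C
Reagents that add atoms: benzyl bromide, BrCc1ccccc1
Why: Williamson etherification in a dipolar aprotic solvent should favour O-benzylation of all three phenols, since the electron-withdrawing butyryl group lowers the carbon nucleophilicity of the ring.

Step 3
Reactants: 4 1-[2,4,6-tris(benzyloxy)phenyl]butan-1-one
Product: 6 1-[2,4,6-tris(benzyloxy)-3,5-diiodophenyl]butan-1-one, via mono-iodide 5 (not isolated)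
Conditions: N-iodosuccinimide (2.3 equiv), CF3CO2H (0.3 equiv), MeCN, 25 °C, dark
Reagents that add atoms: N-iodosuccinimide, O=C1CCC(=O)N1I
Why: Acid-activated electrophilic aromatic iodination should take place twice at the only two ring C–H positions, each ortho or para to three alkoxy groups, while the pendant benzyl rings are far less activated.

Step 4
Reactants: 4 1-[2,4,6-tris(benzyloxy)phenyl]butan-1-one
Product: 8 2,4,6-tris(benzyloxy)-3-butanoylbenzaldehyde, via aryl iminium chloride 7 (not isolated)
Conditions: POCl3 (2 equiv), DMF, 0 °C to 50 °C; then aq NaOAc, 25 °C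
Reagents that add atoms: N,N-dimethylformamide, CN(C)C=O; water, O
Why: Vilsmeier–Haack formylation should attack one of the two equivalent activated ring carbons, and the iminium group installed first deactivates the ring against a second attack before hydrolysis releases the aldehyde.

Step 5
Reactants: 8 2,4,6-tris(benzyloxy)-3-butanoylbenzaldehyde
Product: 9 1-[2,4,6-tris(benzyloxy)-3-(hydroxymethyl)phenyl]butan-1-one
Conditions: NaBH4 (0.5 equiv), THF/MeOH 4:1, −20 °C to 0 °C; then aq NH4Cl
Reagents that add atoms: none
Why: Chemoselective borohydride reduction should consume the aldehyde well before the propyl aryl ketone, which is shielded by two ortho benzyloxy groups.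

Step 6
Reactants: 9 1-[2,4,6-tris(benzyloxy)-3-(hydroxymethyl)phenyl]butan-1-one
Product: 11 1-[2,4,6-tris(benzyloxy)-3-(chloromethyl)phenyl]butan-1-one, via benzylic mesylate 10 (not isolated)
Conditions: MsCl (1.3 equiv), LiCl (4 equiv), 2,4,6-collidine (1.6 equiv), DMF, 0 °C; cold aqueous work-up, crude product used at once
Reagents that add atoms: lithium chloride, [Li+].[Cl-]
Why: Mesylation followed by chloride displacement in the same flask (Collington–Meyers conditions) stays buffered and non-acidic, which should prevent acid-triggered self-alkylation of this easily ionised benzylic system.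

Step 7
Reactants: 11 1-[2,4,6-tris(benzyloxy)-3-(chloromethyl)phenyl]butan-1-one
Product: 12 {[2,4,6-tris(benzyloxy)-3-butanoylphenyl]methyl}zinc chloride (LiCl adduct, THF solution, titrated with I2 and used directly)
Conditions: Zn dust (2 equiv, activated with BrCH2CH2Br and Me3SiCl), LiCl (1.5 equiv), THF, 25 °C
Reagents that add atoms: zinc, [Zn]
Why: LiCl-promoted direct insertion of zinc into a benzylic C–Cl bond is a known route to benzylic zinc chlorides that tolerates ketones, and LiCl keeps the reagent in solution and limits Wurtz coupling.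

Step 8
Reactants: 6 1-[2,4,6-tris(benzyloxy)-3,5-diiodophenyl]butan-1-one (1 equiv); 12 {[2,4,6-tris(benzyloxy)-3-butanoylphenyl]methyl}zinc chloride (2.6 equiv)
Product: 14 nona-O-benzyl three-ring core (1-[2,4,6-tris(benzyloxy)-3,5-bis{[2,4,6-tris(benzyloxy)-3-butanoylphenyl]methyl}phenyl]butan-1-one), via mono-coupled iodide 13 (not isolated)
Conditions: Pd(OAc)2 (5 mol%), SPhos (2-dicyclohexylphosphino-2',6'-dimethoxybiphenyl, 10 mol%), THF, 25 °C to 50 °C; 12 added over 2 h by syringe pump
Reagents that add atoms: none
Why: Zerovalent palladium bound to SPhos should insert into each C–I bond of 6, accept the benzyl group from zinc and release the aryl–CH2 bond by reductive elimination, giving first mono-iodide 13 and then 14. The closest known reaction type is the Negishi coupling of LiCl-solubilised benzylic zinc chlorides with aryl iodides, which tolerates ketones. No ring is closed and no stereocentre is created. The connectivity is set only by where iodine and zinc sit, so the order of rings B, C and D is fixed and the bridges cannot redistribute as they do in acid- or base-mediated condensations; the benzyl–palladium intermediate also has no β-hydrogen to eliminate. Both C–I bonds lie between two benzyloxy groups, so a bulky electron-rich biaryl phosphine is used to speed oxidative addition and reductive elimination at the crowded carbon, and the zinc reagent is added slowly and in excess to hold back bibenzyl formation and protodeiodination.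

Step 9
Reactants: 14 nona-O-benzyl three-ring core
Product: 15 nonaphenol three-ring core (1-{3,5-bis[(3-butanoyl-2,4,6-trihydroxyphenyl)methyl]-2,4,6-trihydroxyphenyl}butan-1-one)
Conditions: H2 (1 atm), 10% Pd/C, EtOAc/MeOH, 25 °C; filtered under argon
Reagents that add atoms: none
Why: Hydrogenolysis of the nine benzyl ethers is neutral, so it should leave the diarylmethane C–C bonds and the hindered aryl ketones untouched and expose no acid or base that could redistribute the bridges.

Step 10
Reactants: 3 butyrylphloroglucinol
Product: 17 butyrylfilicinic acid (2-butanoyl-3,5-dihydroxy-4,4-dimethylcyclohexa-2,5-dien-1-one), via C-methyl ketone 16 (not isolated)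
Conditions: NaOMe (3 equiv), MeI (2.2 equiv), MeOH, 0 °C to 25 °C; then 1 M HCl; chromatography
Reagents that add atoms: iodomethane, CI
Why: Base-mediated dearomative C-methylation of acylphloroglucinols is the classical entry to acylfilicinic acids, the second methyl group entering at the already methylated and more electron-rich carbon, and the product should be separable from under- and over-methylated congeners.

Step 11
Reactants: 17 butyrylfilicinic acid
Product: 18 2-butanoyl-6-[(dimethylamino)methyl]-3,5-dihydroxy-4,4-dimethylcyclohexa-2,5-dien-1-one (Mannich base, isolated as its inner salt)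
Conditions: CH2=NMe2+ I− (1.05 equiv), iPr2NEt (1.0 equiv), CH2Cl2, 0 °C
Reagents that add atoms: N,N-dimethylmethyleneiminium iodide (Eschenmoser's salt), C=[N+](C)C.[I-]
Why: Mannich aminomethylation of the vinylogous acid at C6, its only free enolic carbon, with a preformed iminium salt under anhydrous conditions should be fast enough to leave no free 17 that could form a methylene-bridged dimer.

Step 12
Reactants: 15 nonaphenol three-ring core (1 equiv); 18 Mannich base of butyrylfilicinic acid (2.4 equiv, added in portions)
Product: 21 target CNP0188003.0 (15 in which the free carbon of each outer ring is linked through CH2 to C6 of a butyrylfilicinic acid ring), via methylidene trione 19 (not isolated), via mono-adduct 20 (not isolated)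
Conditions: AcOH (10 equiv), 1,4-dioxane, 60 °C, argon
Reagents that add atoms: none
Why: Thermal loss of dimethylamine from the inner salt should give methide 19, which is captured by Michael-type C-alkylation at the single free carbon of each outer ring of 15 (elimination–addition alkylation with a Mannich base, the controlled form of the classical formaldehyde bridging of acylphloroglucinols), and since the electrophile has no free nucleophilic carbon and the nucleophile carries no one-carbon unit only cross-coupling is possible.

Compound list
1 | phloroglucinol (benzene-1,3,5-triol) | Oc1cc(O)cc(O)c1 | starting material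
2 | butyryl chloride (butanoyl chloride) | CCCC(=O)Cl | starting material
3 | butyrylphloroglucinol, 1-(2,4,6-trihydroxyphenyl)butan-1-one | CCCC(=O)c1c(O)cc(O)cc1O | intermediate
4 | 1-[2,4,6-tris(benzyloxy)phenyl]butan-1-one | CCCC(=O)c1c(OCc2ccccc2)cc(OCc2ccccc2)cc1OCc1ccccc1 | intermediate
5 | 1-[2,4,6-tris(benzyloxy)-3-iodophenyl]butan-1-one (mono-iodide, formed in the flask) | CCCC(=O)c1c(OCc2ccccc2)c(I)c(OCc2ccccc2)cc1OCc1ccccc1 | intermediate
6 | 1-[2,4,6-tris(benzyloxy)-3,5-diiodophenyl]butan-1-one | CCCC(=O)c1c(OCc2ccccc2)c(I)c(OCc2ccccc2)c(I)c1OCc1ccccc1 | intermediate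
7 | {[2,4,6-tris(benzyloxy)-3-butanoylphenyl]methylidene}dimethylammonium chloride (aryl iminium chloride, formed in the flask) | CCCC(=O)c1c(OCc2ccccc2)cc(OCc2ccccc2)c(C=[N+](C)C)c1OCc1ccccc1.[Cl-] | intermediate
8 | 2,4,6-tris(benzyloxy)-3-butanoylbenzaldehyde | CCCC(=O)c1c(OCc2ccccc2)cc(OCc2ccccc2)c(C=O)c1OCc1ccccc1 | intermediate
9 | 1-[2,4,6-tris(benzyloxy)-3-(hydroxymethyl)phenyl]butan-1-one | CCCC(=O)c1c(OCc2ccccc2)cc(OCc2ccccc2)c(CO)c1OCc1ccccc1 | intermediate
10 | [2,4,6-tris(benzyloxy)-3-butanoylphenyl]methyl methanesulfonate (benzylic mesylate, formed in the flask) | CCCC(=O)c1c(OCc2ccccc2)cc(OCc2ccccc2)c(COS(C)(=O)=O)c1OCc1ccccc1 | intermediate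
11 | 1-[2,4,6-tris(benzyloxy)-3-(chloromethyl)phenyl]butan-1-one | CCCC(=O)c1c(OCc2ccccc2)cc(OCc2ccccc2)c(CCl)c1OCc1ccccc1 | intermediate
12 | {[2,4,6-tris(benzyloxy)-3-butanoylphenyl]methyl}zinc chloride (LiCl adduct in THF) | CCCC(=O)c1c(OCc2ccccc2)cc(OCc2ccccc2)c(C[Zn]Cl)c1OCc1ccccc1 | intermediate
13 | 1-[2,4,6-tris(benzyloxy)-3-iodo-5-{[2,4,6-tris(benzyloxy)-3-butanoylphenyl]methyl}phenyl]butan-1-one (mono-coupled iodide, formed in the flask) | CCCC(=O)c1c(OCc2ccccc2)c(I)c(OCc2ccccc2)c(Cc2c(OCc3ccccc3)cc(OCc3ccccc3)c(C(=O)CCC)c2OCc2ccccc2)c1OCc1ccccc1 | intermediate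
14 | nona-O-benzyl three-ring core, 1-[2,4,6-tris(benzyloxy)-3,5-bis{[2,4,6-tris(benzyloxy)-3-butanoylphenyl]methyl}phenyl]butan-1-one | CCCC(=O)c1c(OCc2ccccc2)cc(OCc2ccccc2)c(Cc2c(OCc3ccccc3)c(Cc3c(OCc4ccccc4)cc(OCc4ccccc4)c(C(=O)CCC)c3OCc3ccccc3)c(OCc3ccccc3)c(C(=O)CCC)c2OCc2ccccc2)c1OCc1ccccc1 | intermediate
15 | nonaphenol three-ring core, 1-{3,5-bis[(3-butanoyl-2,4,6-trihydroxyphenyl)methyl]-2,4,6-trihydroxyphenyl}butan-1-one | CCCC(=O)c1c(O)cc(O)c(Cc2c(O)c(Cc3c(O)cc(O)c(C(=O)CCC)c3O)c(O)c(C(=O)CCC)c2O)c1O | intermediate
16 | 1-(2,4,6-trihydroxy-3-methylphenyl)butan-1-one (C-methyl ketone, formed in the flask) | CCCC(=O)c1c(O)cc(O)c(C)c1O | intermediate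
17 | butyrylfilicinic acid, 2-butanoyl-3,5-dihydroxy-4,4-dimethylcyclohexa-2,5-dien-1-one | CCCC(=O)C1=C(O)C(C)(C)C(O)=CC1=O | intermediate
18 | 2-butanoyl-6-[(dimethylamino)methyl]-3,5-dihydroxy-4,4-dimethylcyclohexa-2,5-dien-1-one (Mannich base) | CCCC(=O)C1=C(O)C(C)(C)C(O)=C(CN(C)C)C1=O | intermediate
19 | 2-butanoyl-3-hydroxy-4,4-dimethyl-6-methylidenecyclohex-2-ene-1,5-dione (methide, formed in the flask) | CCCC(=O)C1=C(O)C(C)(C)C(=O)C(=C)C1=O | intermediate
20 | mono-adduct: 15 in which the free carbon of one outer ring is linked through CH2 to C6 of a butyrylfilicinic acid ring (formed in the flask) | CCCC(=O)C1=C(O)C(C)(C)C(O)=C(Cc2c(O)c(Cc3c(O)c(Cc4c(O)cc(O)c(C(=O)CCC)c4O)c(O)c(C(=O)CCC)c3O)c(O)c(C(=O)CCC)c2O)C1=O | intermediate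
21 | CNP0188003.0: 15 in which the free carbon of each outer ring is linked through CH2 to C6 of a butyrylfilicinic acid ring (no stereocentre) | CCCC(=O)C1=C(O)C(C)(C)C(O)=C(Cc2c(O)c(Cc3c(O)c(Cc4c(O)c(CC5=C(O)C(C)(C)C(O)=C(C(=O)CCC)C5=O)c(O)c(C(=O)CCC)c4O)c(O)c(C(=O)CCC)c3O)c(O)c(C(=O)CCC)c2O)C1=O | target

Total step count: 12 steps.
Longest linear sequence: 9 steps (steps 1, 2, 4, 5, 6, 7, 8, 9 and 12, from phloroglucinol).

Steps most likely to fail

Step 8 (double Negishi coupling). The second coupling, at a C–I bond wedged between two benzyloxy groups, may stall after the first, so that reduction of the remaining C–I bond and homocoupling of the benzylic zinc reagent outrun cross-coupling. The fallback makes the two inner bridges with conventional polarity. It sets out from 3 and 9: unprotected 3 is alkylated at its two free ring carbons by 9 (2.1 equiv) with TsOH·H2O (5 mol%) in MeCN at 0 °C. This is a Friedel–Crafts benzylation through the stabilised benzylic cation, in which the free triol ring is far more nucleophilic than the acylated tris-ether ring of 9. It should give the hexa-O-benzyl three-ring core F1, and hydrogenolysis of F1 under the conditions of step 9 comes back to the route at 15.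

Step 12 (attachment of rings A and E). Methide 19 may condense with itself faster than it is captured at the crowded outer-ring carbons, and prolonged heating with liberated amine may redistribute the existing bridges by retro-Michael fragmentation. The fallback reverses the roles of the partners. It sets out from 15 (with 17 from step 10): aminomethylation of both free outer-ring carbons with CH2=NMe2+ I− (2.2 equiv, iPr2NEt, THF/CH2Cl2, 0 °C) should give the bis(dimethylaminomethyl) three-ring core F2, which has no nucleophilic ring carbon left. Warming F2 with 17 (3 equiv) in 1,4-dioxane/AcOH at 60 °C releases the ortho-quinone methides, which are trapped by C6 of 17, and the sequence comes back to the route at 21; excess 17 is removed by chromatography.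

Step 7 (zinc insertion). The electron-rich benzylic chloride may ionise on the metal surface, so that Wurtz dimerisation and Friedel–Crafts oligomerisation lower the titre of the zinc reagent below what the slow-addition protocol needs. The fallback replaces zinc by boron. It sets out from 11: Pd-catalysed borylation with bis(pinacolato)diboron (Pd(dba)2, tris(4-methoxyphenyl)phosphine, KOAc, toluene, 50 °C) should give the benzylic pinacol boronate F3, which can be purified and stored. Double Suzuki–Miyaura coupling of F3 (2.5 equiv) with 6 (Pd(OAc)2, SPhos, K3PO4, toluene/H2O, 80 °C) forms the same two aryl–CH2 bonds and comes back to the route at 14.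

Further compounds
F1 | step 8 | hexa-O-benzyl three-ring core, 1-[3,5-bis{[2,4,6-tris(benzyloxy)-3-butanoylphenyl]methyl}-2,4,6-trihydroxyphenyl]butan-1-one | CCCC(=O)c1c(OCc2ccccc2)cc(OCc2ccccc2)c(Cc2c(O)c(Cc3c(OCc4ccccc4)cc(OCc4ccccc4)c(C(=O)CCC)c3OCc3ccccc3)c(O)c(C(=O)CCC)c2O)c1OCc1ccccc1
F2 | step 12 | bis(dimethylaminomethyl) three-ring core, 15 carrying a CH2NMe2 group on the free carbon of each outer ring | CCCC(=O)c1c(O)c(CN(C)C)c(O)c(Cc2c(O)c(Cc3c(O)c(CN(C)C)c(O)c(C(=O)CCC)c3O)c(O)c(C(=O)CCC)c2O)c1O
F3 | step 7 | 1-{2,4,6-tris(benzyloxy)-3-[(4,4,5,5-tetramethyl-1,3,2-dioxaborolan-2-yl)methyl]phenyl}butan-1-one | CCCC(=O)c1c(OCc2ccccc2)cc(OCc2ccccc2)c(CB2OC(C)(C)C(C)(C)O2)c1OCc1ccccc1
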